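**The percent trap.** Percent misleads here. At 60.0 min amber reads 41.7% and red 25.6%, a lower percentage for more solid. In concentration, amber holds 0.0584 M and red 0.0589 M. As a reading, c(target) at that time does not follow the charge in these runs.

| setting | amber | grey | red | alpha | gamma | zeta |
|---|---|---|---|---|---|---|
| solid substrate | 0.14 M | 0.19 M | 0.23 M | 0.12 M | 0.20 M | 0.30 M |
| protic impurity | 0.090 M | 0.090 M | 0.090 M | 0.0900 M | 0.0900 M | 0.0900 M |
| remark | run made earlier | run made earlier | run made earlier |  |  |  |
| time |  |  |  | 2.0 h | 2.0 h | 2.0 h |

| run | time / min | target / % |
|---|---|---|
| amber | 5.00 | 0.2 |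
| amber | 12.0 | 3.3 |
| amber | 25.0 | 11.4 |
| amber | 60.0 | 41.7 |
| grey | 15.0 | 3.6 |
| grey | 30.0 | 11.0 |
| grey | 50.0 | 24.1 |
| grey | 60.0 | 30.8 |
| red | 5.00 | 0.4 |
| red | 12.0 | 2.6 |
| red | 25.0 | 8.0 |
| red | 60.0 | 25.6 |

(each reading ± 0.5 percentage points)

- solid substrate is a solid; its amount is given per volume of the solution
- what was read earlier has a scatter of 0.5 percentage points, one standard deviation
- at the start none of the solid substrate is in solution
- "hardly changes" means that all values lie within two and a half points (for a concentration: within two and a half percent of the largest)

1. [target] at the end for alpha, gamma, zeta, in this order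
2. the shape of the row from first to last (rises all the way / falls, then rises / hardly changes / falls all the way / rises, then falls)

**The rate.** Early on the rate is low: amber gains 6.20 × 10⁻⁴ M min⁻¹ between its first two readings. Later chords in the three runs average 0.00121 M min⁻¹, so as a reading that first stretch of amber runs at about half of that.

**Counting turnovers.** We hold this rate from the mean level at 60.0 min, 0.0586 M, up to 2.0 h. That gives the reach, 0.131 M: the c(target) that the held rate gives at the end. Reach divided by the charge is the turnover count.

Alpha counts 1.09, more than one. Alpha's rate must therefore slow. If alpha stands at the mean level at 60.0 min, its charge then allows an average of 0.00102 M min⁻¹, which is 0.843 of the held rate. Gamma counts 0.655 and zeta 0.437, both below one, so the count forces no slowing on them. We commit to alpha below its charge, and to gamma and zeta level near the reach.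

**The forecast.** It gives 0.11 M, 0.135 M and 0.136 M, and says the row rises all the way: “Gamma and zeta should both reach this, since solid remains present.” Its gamma value stands above our reach.

**The flask.** The row is 0.0740 M, 0.117 M, 0.143 M; it rises all the way.

    target ⇌ isomer of the product (K = 0.410, k = 0.00100 min⁻¹)
    solid substrate ⇌ starting material, rate k2*(cs2 - [starting material]) while solid is left; crystals form when [starting material] > cs2 (solubility = 0.180 M, k = 0.0190 min⁻¹)
    starting material ⇌ other conformer (K = 0.640, k = 0.0150 min⁻¹)
    starting material → target (k = 0.0220 min⁻¹)
    other conformer + protic impurity → quenched substrate (k = 0.0350 M⁻¹ min⁻¹)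
    other conformer → isomer of the product (k = 0.170 min⁻¹)

In alpha at the end, target stands at 61.6% and isomer of the product at 33.9%. Target thus holds a share of 0.645 of the two. Dividing the reach by this share counts both products. With alpha's share, zeta then counts 0.677 turnovers. Zeta's target and isomer of the product together hold 73.2% of its charge.

The data are simulated from invented constants, noise included.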